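**Retrosynthetic overview**
1. Target 21 ⇒ bis-spiro cyclobutanone 20 by a catalyst-controlled Baeyer–Villiger ring expansion (four- to five-membered ring); this key step forms the lactone and sets C13.
2. 20 ⇒ alkynol 15 by gold-catalysed 5-exo cycloisomerisation (oxolane ring), dichloroketene [2+2] (cyclobutanone) and dechlorination.
3. 15 ⇒ decalin keto enol ether 9 + a butynyl Grignard reagent (C9–C11 bond, 9α-OH), then C6 reduction and acetylation.
4. 9 ⇒ ring B enone 3: ring A is annulated by conjugate addition of a ketal Grignard reagent (C10 quaternary centre), aldol condensation and methyl cuprate addition (C4 gem-dimethyl).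
5. 3 ⇒ m-cresol 1 by oxidative dearomatisation and enantioselective copper-catalysed methyl addition. Ring order: B (from the arene), A, oxolane, cyclobutanone, lactone.

Assumption: labdane numbering is used for descriptors (C1–C10 decalin, C11–C16 side chain, C17 on C8, C18/C19 on C4, C20 on C10); β is the face of the C10 methyl; the target is (5S,6R,8R,9R,10S,13S).

**Step 1**
Reactants: 1 3-methylphenol (m-cresol)
Product: 2 4,4-dimethoxy-3-methylcyclohexa-2,5-dien-1-one
Conditions: PhI(OAc)2 (2.2 equiv), MeOH, 0 °C to rt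
Reagents that add atoms: methanol (CO)
Why: Oxidative dearomatisation of a phenol with a trivalent iodine oxidant: two successive two-electron oxidations with para capture by methanol give the p-quinone monoketal, which carries the C6 carbonyl, the masked C9 carbonyl and the C10 methyl of ring B; no stereocentre is formed.

**Step 2**
Reactants: 2 4,4-dimethoxy-3-methylcyclohexa-2,5-dien-1-one
Product: 3 (5S)-4,4-dimethoxy-3,5-dimethylcyclohex-2-en-1-one
Conditions: Me2Zn (1.5 equiv), Cu(OTf)2 (2 mol %), (R,S,S)-binaphthyl phosphoramidite of bis(1-phenylethyl)amine (4 mol %), toluene, −25 °C; aq NH4Cl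
Reagents that add atoms: dimethylzinc (C[Zn]C)
Why: Copper-catalysed enantioselective conjugate addition of a dialkylzinc occurs only at the unsubstituted enone arm (the β-methyl arm is inert to dialkylzincs), and the ligand antipode that gives the 5S adduct is used; this C8 centre relays the absolute configuration to C10 in step 3 and is itself re-equilibrated in step 4.

**Step 3**
Reactants: 3 (5S)-4,4-dimethoxy-3,5-dimethylcyclohex-2-en-1-one; 4 2-(3-chloropropyl)-2-methyl-1,3-dioxolane
Product: 6 {[(3S,5S)-4,4-dimethoxy-3,5-dimethyl-3-[3-(2-methyl-1,3-dioxolan-2-yl)propyl]cyclohex-1-en-1-yl]oxy}trimethylsilane, via Grignard reagent 5 (not isolated)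
Conditions: 4, Mg, THF, 50 °C; then 3, CuBr·SMe2 (10 mol %), TMSCl (2 equiv), DMPU, THF, −78 to −30 °C; Et3N, pH 7 work-up
Reagents that add atoms: chlorotrimethylsilane (C[Si](C)(C)Cl)
Why: Copper-catalysed, TMSCl-accelerated conjugate addition of a Grignard reagent: the alkyl group enters the β-methyl enone by axial attack trans to the C5 methyl (the rule for 5-substituted cyclohexenones), which sets the C10 quaternary centre as S, and the enolate is trapped as its silyl enol ether.

**Step 4**
Reactants: 6 {[(3S,5S)-4,4-dimethoxy-3,5-dimethyl-3-[3-(2-methyl-1,3-dioxolan-2-yl)propyl]cyclohex-1-en-1-yl]oxy}trimethylsilane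
Product: 8 (2R,8aS)-2,5,8a-trimethyl-2,3,6,7,8,8a-hexahydronaphthalene-1,4-dione, via triketone 7 (not isolated)
Conditions: 1 M HCl, THF, rt; then KOH, MeOH, 60 °C
Reagents that add atoms: water (O)
Why: Acid hydrolysis of the silyl enol ether and both ketals is followed by a base-mediated intramolecular aldol condensation (the ring-closing half of a Robinson annulation) in which the C5 enolate of the C6 ketone attacks the unhindered methyl ketone to close ring A, while C8, now alpha to the C9 ketone, epimerises to the equatorial 8α-methyl (2R) isomer anti to the axial C10 methyl.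

**Step 5**
Reactants: 8 (2R,8aS)-2,5,8a-trimethyl-2,3,6,7,8,8a-hexahydronaphthalene-1,4-dione
Product: 9 (2R,8aS)-2,5,5,8a-tetramethyl-4-[(trimethylsilyl)oxy]-3,5,6,7,8,8a-hexahydronaphthalen-1(2H)-one
Conditions: Me2CuLi (from MeLi and CuI, 2.5 equiv), TMSCl (4 equiv), Et2O–THF, −78 to 0 °C; Et3N, aq NH4Cl/NH3 work-up
Reagents that add atoms: lithium dimethylcuprate ([Li+].C[Cu-]C); chlorotrimethylsilane (C[Si](C)(C)Cl)
Why: Organocuprate conjugate addition to the s-cis alkylidene-type enone (as with pulegone) creates the C4 gem-dimethyl group without a new stereocentre, and TMSCl both accelerates the addition and leaves C6 masked as its silyl enol ether so that only the C9 ketone is free for step 6.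

**Step 6**
Reactants: 9 (2R,8aS)-2,5,5,8a-tetramethyl-4-[(trimethylsilyl)oxy]-3,5,6,7,8,8a-hexahydronaphthalen-1(2H)-one; 10 (4-bromobut-1-yn-1-yl)trimethylsilane
Product: 14 (1R,2R,4R,4aS,8aS)-1-(but-3-yn-1-yl)-2,5,5,8a-tetramethyldecahydronaphthalene-1,4-diol, via Grignard reagent 11 (not isolated), via bis-silyl adduct 12 (not isolated), via hydroxy ketone 13 (not isolated)
Conditions: 10, Mg, THF; then 9, LaCl3·2LiCl (0.3 equiv), THF, 0 °C; then MeOH, K2CO3, rt; then NaBH4, 0 °C
Reagents that add atoms: none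
Why: Lanthanide-promoted Grignard 1,2-addition to the hindered C9 ketone follows the equatorial β trajectory (as with 2,2,6-trimethylcyclohexanones) and gives the axial 9α-OH cis to the 8α-methyl; methanolysis then removes both silyl groups with protonation of C5 from the α face (trans-decalin, also the thermodynamic outcome), and NaBH4 attacks the C6 ketone from the α face because the β face is screened by the syn-axial 4β and 10β methyls, giving the axial 6β-alcohol.

**Step 7**
Reactants: 14 (1R,2R,4R,4aS,8aS)-1-(but-3-yn-1-yl)-2,5,5,8a-tetramethyldecahydronaphthalene-1,4-diol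
Product: 15 (1R,3R,4R,4aS,8aS)-4-(but-3-yn-1-yl)-4-hydroxy-3,4a,8,8-tetramethyldecahydronaphthalen-1-yl acetate
Conditions: Ac2O, DMAP, Et3N, CH2Cl2, 40 °C
Reagents that add atoms: acetic anhydride (CC(=O)OC(C)=O)
Why: DMAP-catalysed acylation esterifies the secondary 6β-alcohol, while the tertiary 9α-alcohol flanked by C8 and the quaternary C10 is inert.

**Step 8**
Reactants: 15 (1R,3R,4R,4aS,8aS)-4-(but-3-yn-1-yl)-4-hydroxy-3,4a,8,8-tetramethyldecahydronaphthalen-1-yl acetate; 16 trichloroacetyl chloride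
Product: 19 6β-acetoxy-14,14-dichloro-9α,13-epoxy-15,16-cyclolabdan-15-one (C13 epimer mixture), via enol ether 17 (not isolated), via dichloroketene 18 (not isolated)
Conditions: AuCl (2 mol %), K2CO3 (10 mol %), MeCN, rt; filter, switch to Et2O; 16, Zn/Cu couple, POCl3, 0 °C to rt
Reagents that add atoms: none
Why: Gold-catalysed 5-exo-dig hydroalkoxylation (cycloisomerisation) of the γ-alkynol gives the 2-methyleneoxolane, whose electron-rich C13=C16 bond undergoes the regiospecific ketene–enol ether [2+2] cycloaddition (CCl2 carbon to the oxygen-bearing C13); the C13 centre forms as a mixture, which does not matter because step 9 makes the two ring arms identical.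

**Step 9**
Reactants: 19 6β-acetoxy-14,14-dichloro-9α,13-epoxy-15,16-cyclolabdan-15-one
Product: 20 6β-acetoxy-9α,13-epoxy-15,16-cyclolabdan-15-one
Conditions: Zn dust, AcOH, rt
Reagents that add atoms: none
Why: Zinc-mediated reductive dechlorination of an α,α-dichlorocyclobutanone leaves both α-carbons as CH2, so C13 is no longer stereogenic and the acetate and oxolane are untouched.

**Step 10**
Reactants: 20 6β-acetoxy-9α,13-epoxy-15,16-cyclolabdan-15-one
Product: 21 (13S)-6β-acetoxy-9α,13-epoxylabdane 15→16 lactone (C15 carbonyl, C16 on the ring oxygen)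
Conditions: 3,3'-bis(2,4,6-triisopropylphenyl)binaphthyl hydrogen phosphate (10 mol %), 30% aq H2O2 (1.5 equiv), CHCl3, −40 °C
Reagents that add atoms: hydrogen peroxide (OO)
Why: Proposed new method: a chiral-Brønsted-acid-catalysed Baeyer–Villiger ring expansion used for the first time on a 3,3-disubstituted (3-alkoxy-3-alkyl) spirocyclobutanone whose two ring CH2 groups are diastereotopic but constitutionally identical, so there is no electronic substrate bias and the stereogenic decalin is four bonds from the carbonyl; the acid adds H2O2 to the strained ketone and holds the Criegee perhydrate by a P=O···H–O / P–O–H···O–O hydrogen-bond pair, and its triisopropylphenyl pocket is expected to orient the spiro-oxolane so that only the C–CH2 bond syn to C10 across the oxolane is antiperiplanar to the O–O bond; that CH2 migrates to oxygen, the four-membered ring expands to the γ-lactone and C13 is set as S (both catalyst antipodes are screened and the matched one is used); closest known reaction: chiral phosphoric acid/H2O2 desymmetrising Baeyer–Villiger oxidation of prochiral 3-monosubstituted cyclobutanones.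

**Compound list**
1 | 3-methylphenol (m-cresol) | Cc1cccc(O)c1 | starting material
2 | 4,4-dimethoxy-3-methylcyclohexa-2,5-dien-1-one | COC1(OC)C=CC(=O)C=C1C | intermediate
3 | (5S)-4,4-dimethoxy-3,5-dimethylcyclohex-2-en-1-one | O=C1C=C(C)C(OC)(OC)[C@@H](C)C1 | intermediate
4 | 2-(3-chloropropyl)-2-methyl-1,3-dioxolane | CC1(CCCCl)OCCO1 | starting material
5 | [3-(2-methyl-1,3-dioxolan-2-yl)propyl]magnesium chloride | CC1(CCC[Mg]Cl)OCCO1 | intermediate
6 | {[(3S,5S)-4,4-dimethoxy-3,5-dimethyl-3-[3-(2-methyl-1,3-dioxolan-2-yl)propyl]cyclohex-1-en-1-yl]oxy}trimethylsilane | C[Si](C)(C)OC1=C[C@](C)(CCCC2(C)OCCO2)C(OC)(OC)[C@@H](C)C1 | intermediate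
7 | (2S,6S)-2,6-dimethyl-2-(4-oxopentyl)cyclohexane-1,4-dione | O=C1C[C@](C)(CCCC(C)=O)C(=O)[C@@H](C)C1 | intermediate
8 | (2R,8aS)-2,5,8a-trimethyl-2,3,6,7,8,8a-hexahydronaphthalene-1,4-dione (C4=C5 enone, C6 and C9 ketones, 8α-Me, 10β-Me) | O=C1C[C@@H](C)C(=O)[C@@]2(C)CCCC(C)=C12 | intermediate
9 | (2R,8aS)-2,5,5,8a-tetramethyl-4-[(trimethylsilyl)oxy]-3,5,6,7,8,8a-hexahydronaphthalen-1(2H)-one | C[Si](C)(C)OC1=C2C(C)(C)CCC[C@]2(C)C(=O)[C@H](C)C1 | intermediate
10 | (4-bromobut-1-yn-1-yl)trimethylsilane | C[Si](C)(C)C#CCCBr | starting material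
11 | [4-(trimethylsilyl)but-3-yn-1-yl]magnesium bromide | C[Si](C)(C)C#CCC[Mg]Br | intermediate
12 | (1R,2R,8aS)-2,5,5,8a-tetramethyl-1-[4-(trimethylsilyl)but-3-yn-1-yl]-4-[(trimethylsilyl)oxy]-1,2,3,5,6,7,8,8a-octahydronaphthalen-1-ol (9α-OH) | C[Si](C)(C)OC1=C2C(C)(C)CCC[C@]2(C)[C@@](O)(CCC#C[Si](C)(C)C)[C@H](C)C1 | intermediate
13 | (3R,4R,4aS,8aS)-4-(but-3-yn-1-yl)-4-hydroxy-3,4a,8,8-tetramethyloctahydronaphthalen-1(2H)-one | O=C1C[C@@H](C)[C@](O)(CCC#C)[C@@]2(C)CCCC(C)(C)[C@H]12 | intermediate
14 | (1R,2R,4R,4aS,8aS)-1-(but-3-yn-1-yl)-2,5,5,8a-tetramethyldecahydronaphthalene-1,4-diol (6β-OH, 9α-OH) | O[C@@H]1C[C@@H](C)[C@](O)(CCC#C)[C@@]2(C)CCCC(C)(C)[C@H]12 | intermediate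
15 | (1R,3R,4R,4aS,8aS)-4-(but-3-yn-1-yl)-4-hydroxy-3,4a,8,8-tetramethyldecahydronaphthalen-1-yl acetate | CC(=O)O[C@@H]1C[C@@H](C)[C@](O)(CCC#C)[C@@]2(C)CCCC(C)(C)[C@H]12 | intermediate
16 | trichloroacetyl chloride | ClC(Cl)(Cl)C(Cl)=O | starting material
17 | 6β-acetoxy-9α,13-epoxy-14,15-dinorlabd-13(16)-ene (2-methyleneoxolane spiro-fused at C9) | CC(=O)O[C@@H]1C[C@@H](C)[C@]2(CCC(=C)O2)[C@@]2(C)CCCC(C)(C)[C@H]12 | intermediate
18 | dichloroketene | ClC(Cl)=C=O | intermediate
19 | 6β-acetoxy-14,14-dichloro-9α,13-epoxy-15,16-cyclolabdan-15-one (C13 epimer mixture) | CC(=O)O[C@@H]1C[C@@H](C)[C@]2(CCC3(CC(=O)C3(Cl)Cl)O2)[C@@]2(C)CCCC(C)(C)[C@H]12 | intermediate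
20 | 6β-acetoxy-9α,13-epoxy-15,16-cyclolabdan-15-one | CC(=O)O[C@@H]1C[C@@H](C)[C@]2(CCC3(CC(=O)C3)O2)[C@@]2(C)CCCC(C)(C)[C@H]12 | intermediate
21 | (5S,6R,8R,9R,10S,13S)-6β-acetoxy-9α,13-epoxylabdane 15→16 lactone | CC(=O)O[C@@H]1C[C@@H](C)[C@]2(CC[C@]3(COC(=O)C3)O2)[C@@]2(C)CCCC(C)(C)[C@H]12 | target

**Totals**
Total step count: 10. Longest linear sequence: 10 steps (from 1).

**Three steps most likely to fail**

Step 3 (quaternary C10 next to the ketal carbon). The β-methyl enone flanked by C(OMe)2 may resist cuprate addition or give 1,2-addition. If the facial preference turns out cis instead of trans, the other ligand antipode in step 2 corrects the absolute configuration. The fallback sets out from 3 and comes back at 8. Allylmagnesium bromide adds 1,2 to the ketone of 3 (THF, −78 °C) trans to the C5 methyl and gives (1R,5S)-4,4-dimethoxy-3,5-dimethyl-1-(prop-2-en-1-yl)cyclohex-2-en-1-ol F1. KH and 18-crown-6 (THF, rt) then trigger an anionic oxy-Cope rearrangement that delivers the allyl group suprafacially to the β-methyl carbon and gives (3S,5S)-4,4-dimethoxy-3,5-dimethyl-3-(prop-2-en-1-yl)cyclohexan-1-one F2. Cross-metathesis with but-3-en-2-one (second-generation Grubbs catalyst, CH2Cl2, 40 °C) gives (3S,5S)-4,4-dimethoxy-3,5-dimethyl-3-[(2E)-4-oxopent-2-en-1-yl]cyclohexan-1-one F3. Hydrogenation (H2, Pd/C, EtOAc) gives (3S,5S)-4,4-dimethoxy-3,5-dimethyl-3-(4-oxopentyl)cyclohexan-1-one F4, which under the conditions of step 4 gives 8.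

Step 6 (Grignard addition to the C9 ketone flanked by a quaternary and a tertiary carbon). Enolisation towards C8 or low conversion is the risk. The fallback sets out from 9 and comes back at 14. Allylmagnesium bromide, which adds to very hindered ketones through a cyclic six-centre transition state, is used in place of 11 and followed by the same K2CO3/MeOH and NaBH4 treatment to give (1R,2R,4R,4aS,8aS)-2,5,5,8a-tetramethyl-1-(prop-2-en-1-yl)decahydronaphthalene-1,4-diol F5. Hydroboration (9-BBN, THF; NaOH, H2O2) gives (1R,2R,4R,4aS,8aS)-1-(3-hydroxypropyl)-2,5,5,8a-tetramethyldecahydronaphthalene-1,4-diol F6. TEMPO with PhI(OAc)2 oxidises only the primary alcohol, and the lactol formed with the 9-OH goes on to 6β-hydroxy-14,15,16-trinorlabdan-13,9α-olide F7. DIBAL-H (CH2Cl2, −78 °C) gives the lactol 9α,13-epoxy-14,15,16-trinorlabdane-6β,13-diol F8. The Ohira–Bestmann reagent (dimethyl (1-diazo-2-oxopropyl)phosphonate, K2CO3, MeOH) converts this masked aldehyde into the terminal alkyne 14.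

Step 10 (proposed new catalyst-controlled Baeyer–Villiger). The catalyst may not distinguish the two CH2 arms, since O and CH2 at C13 differ little in size. The fallback uses known chemistry, sets out from 19 and comes back at 21. The chlorines are kept: mCPBA with NaHCO3 (CH2Cl2, 0 °C) effects the chlorine-directed regioselective Baeyer–Villiger oxidation in which the CH2 and not the CCl2 carbon migrates, giving 6β-acetoxy-14,14-dichloro-9α,13-epoxylabdane 15→16 lactone F9 as chromatographically separable C13 epimers. Zn in AcOH then dechlorinates the 13R epimer to 21. In this variant C13 is decided by the face selectivity of the ketene cycloaddition in step 8. The unwanted epimer, after dechlorination, can be recycled with DBU through retro-oxa-Michael opening to the butenolide and re-closure.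

**Further compounds**
F1 | step 3 | (1R,5S)-4,4-dimethoxy-3,5-dimethyl-1-(prop-2-en-1-yl)cyclohex-2-en-1-ol | C=CC[C@]1(O)C=C(C)C(OC)(OC)[C@@H](C)C1
F2 | step 3 | (3S,5S)-4,4-dimethoxy-3,5-dimethyl-3-(prop-2-en-1-yl)cyclohexan-1-one | O=C1C[C@](C)(CC=C)C(OC)(OC)[C@@H](C)C1
F3 | step 3 | (3S,5S)-4,4-dimethoxy-3,5-dimethyl-3-[(2E)-4-oxopent-2-en-1-yl]cyclohexan-1-one | O=C1C[C@](C)(C/C=C/C(C)=O)C(OC)(OC)[C@@H](C)C1
F4 | step 3 | (3S,5S)-4,4-dimethoxy-3,5-dimethyl-3-(4-oxopentyl)cyclohexan-1-one | O=C1C[C@](C)(CCCC(C)=O)C(OC)(OC)[C@@H](C)C1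
F5 | step 6 | (1R,2R,4R,4aS,8aS)-2,5,5,8a-tetramethyl-1-(prop-2-en-1-yl)decahydronaphthalene-1,4-diol | O[C@@H]1C[C@@H](C)[C@](O)(CC=C)[C@@]2(C)CCCC(C)(C)[C@H]12
F6 | step 6 | (1R,2R,4R,4aS,8aS)-1-(3-hydroxypropyl)-2,5,5,8a-tetramethyldecahydronaphthalene-1,4-diol | O[C@@H]1C[C@@H](C)[C@](O)(CCCO)[C@@]2(C)CCCC(C)(C)[C@H]12
F7 | step 6 | 6β-hydroxy-14,15,16-trinorlabdan-13,9α-olide | O[C@@H]1C[C@@H](C)[C@]2(CCC(=O)O2)[C@@]2(C)CCCC(C)(C)[C@H]12
F8 | step 6 | 9α,13-epoxy-14,15,16-trinorlabdane-6β,13-diol (lactol, anomer mixture) | O[C@@H]1C[C@@H](C)[C@]2(CCC(O)O2)[C@@]2(C)CCCC(C)(C)[C@H]12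
F9 | step 10 | 6β-acetoxy-14,14-dichloro-9α,13-epoxylabdane 15→16 lactone (C13 as in 21) | CC(=O)O[C@@H]1C[C@@H](C)[C@]2(CC[C@]3(COC(=O)C3(Cl)Cl)O2)[C@@]2(C)CCCC(C)(C)[C@H]12
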